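The readings were generated by integration for an exercise; the scatter is artificial.

The chemist who charged this flask asked when it holds most target and how much, so I first sorted the given numbers by what an error in each costs.

- north-east: starting material 0.019 M; partner 0.037 M; run made earlier
- flask: starting material 0.039 M; partner 0.0370 M; time 15 d

- north-east (time / d: target / %, starting material / %): 0.333: 1.4, 84.4; 0.625: 6.1, 73.3; 1.25: 17.4, 51.5; 2.50: 39.6, 26.5; 5.00: 60.5, 7.3

(readings scatter by 0.5 percentage points)

* when, up to 15 d, the flask holds most target
* the amount of target, in percent of the starting material charged, at that time

- the analysis behind the earlier runs scatters by 0.5 percentage points, standard deviation

The first number I needed was k, the first-order constant of starting material, taken from the first and last north-east readings. The scatter on the last reading moves k by 2.80%, so it is cheap. The charges enter differently. Target lags, so I assumed an intermediate that takes up one partner on its way to target, and then an error in either charge passes directly into the passage ceiling, the charged partner over the charged starting material, 94.9%, which is the most of the starting material that can pass that step. As for the values, k was 0.524 d⁻¹, a half-life of 1.32 d. The same ratio in the north-east run was 195%. This flask's ceiling lies below the full charge of starting material and the north-east ratio above it, so I expected partner to fall lower here and committed to a peak under the last north-east reading of 60.5%.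

The forecast said 63% at 15 d, holding that “it should rise to a plateau”. The flask gave 53.4% at 6.23 d.

    starting material → intermediate (k = 0.0220 h⁻¹)
    partner + intermediate → target (k = 0.870 M⁻¹ h⁻¹)
    target → over-reaction product (k = 0.00350 h⁻¹)

With the turning of target into over-reaction product taken away, this flask reaches 88.0%, still under its ceiling. That step took 35 percentage points from this flask's peak. In the neighbour flask with 0.098 M of starting material, the ceiling is 37.8%, which makes partner the limiting reagent. Computed, 0% of partner is left at the end, target and over-reaction product together hold 37.8%, and the best target is 29.4%.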